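**Plan**
Perlatolic acid is achiral, so no stereocentre has to be controlled. The only one met on the way, a ketal carbon in the cycloadduct, vanishes on aromatisation.
The retrosynthesis cuts, in this order: the benzyl ester that masks the CO2H; the C1–C2 and C5–C6 bonds of ring A; the depside C(=O)–O bond to O4 of ring B; the C1–CO2H bond of ring B.
The ring A cut is possible because ring A has its ester carbon on C1 between pentyl on C6 and OH on C2, with OMe on C4. C1 and C6 are therefore the alkyne carbons of an oct-2-ynoyl ester on O4 of ring B, and C2–C5 are the four carbons of a 1,3-dimethoxy-1-silyloxybutadiene with its oxygens on C2 and C4.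
Forward: ring B comes from olivetol (carboxylation, benzyl ester), its 4-OH is acylated with oct-2-ynoic acid, ring A is built onto this ynoate by Diels–Alder addition of the diene with aromatisation, and hydrogenolysis frees the acid.

Key step: step 5

Remark: the silyloxydiene is used as the geometric mixture at its ketene acetal double bond that the enolisation delivers, and the cycloadduct of the key step is racemic at its ketal carbon. Both elements disappear when ring A becomes aromatic, so the SMILES of these two compounds carry no stereodescriptor.

**Step 1**
Reactants: 1 olivetol (5-pentylbenzene-1,3-diol)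
Product: 2 olivetolic acid (2,4-dihydroxy-6-pentylbenzoic acid)
Conditions: MeOMgOCO2Me (2 M in DMF, excess), 120 °C; then cold 2 M HCl
Reagents that add atoms: methyl magnesium carbonate (methoxymagnesium methyl carbonate), COC(=O)O[Mg]OC
Why: In this Kolbe–Schmitt-type carboxylation the magnesium phenoxide is carboxylated ortho to one oxygen and para to the other (C4 and C6 of olivetol are equivalent by symmetry), and the chelated magnesium salicylate that results should pull the equilibrium towards the acid.

**Step 2**
Reactants: 2 olivetolic acid; 3 benzyl bromide
Product: 4 benzyl olivetolate (benzyl 2,4-dihydroxy-6-pentylbenzoate)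
Conditions: BnBr, KHCO3, DMF, rt
Reagents that add atoms: none
Why: In this SN2 O-alkylation of a carboxylate, hydrogencarbonate deprotonates only the carboxylic acid, so benzyl bromide should alkylate the carboxylate and leave both phenols free.

**Step 3**
Reactants: 4 benzyl olivetolate; 5 oct-2-ynoic acid
Product: 6 benzyl 2-hydroxy-4-(oct-2-ynoyloxy)-6-pentylbenzoate
Conditions: DCC, DMAP (5 mol%), CH2Cl2, −20 to 0 °C
Reagents that add atoms: none
Why: In this Steglich esterification the activated ynoic acid should acylate the free 4-OH, because the 2-OH is tied up in a hydrogen bond to the neighbouring benzyl ester carbonyl, and the low temperature and small amount of DMAP hold back conjugate addition to the triple bond.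

**Step 4**
Reactants: 7 methyl (E)-3-methoxybut-2-enoate
Product: 8 1,3-dimethoxy-1-(trimethylsilyloxy)buta-1,3-diene (Brassard diene)
Conditions: LiN(iPr)2 (commercial solution), THF, −78 °C; then Me3SiCl, −78 °C to rt
Reagents that add atoms: chlorotrimethylsilane, C[Si](C)(C)Cl
Why: γ-Deprotonation of the vinylogous carbonate-type ester to its lithium dienolate followed by O-silylation (silyl ketene acetal formation) is the standard way to this class of 1,1,3-trioxygenated dienes.

**Step 5**
Reactants: 6 benzyl 2-hydroxy-4-(oct-2-ynoyloxy)-6-pentylbenzoate; 8 1,3-dimethoxy-1-(trimethylsilyloxy)buta-1,3-diene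
Product: 11 benzyl perlatolate, via silyl ether 9 (not isolated), via cycloadduct 10 (not isolated)
Conditions: BSA, PhMe, 60 °C; then 8 (3 equiv, in two portions), 110 °C, sealed tube; then 1 M HCl, THF, rt
Reagents that add atoms: none
Why: N,O-Bis(trimethylsilyl)acetamide first converts the chelated ring B phenol into its trimethylsilyl ether 9, so that no acidic hydrogen destroys the silyl ketene acetal. Diene 8 then adds to the ynoate in a thermal, asynchronous, normal-electron-demand Diels–Alder reaction, in which the unsubstituted diene terminus C4 bonds to the pentyl-bearing β-carbon of the ynoate and the ketene acetal carbon C1 to the α-carbon, giving the cyclohexa-1,4-diene ketal 10. Dilute acid cleaves both silyl ethers, the hemiketal expels methanol to a cyclohexadienone and this enolises to the hydrogen-bonded 2-hydroxy-4-methoxybenzoate; the closest known reaction type is the Diels–Alder benzannulation of Brassard-type 1,1,3-trioxygenated dienes with acetylenic esters to 2-hydroxy-4-methoxybenzoates. Ring A is closed as a six-membered carbocycle by intermolecular [4+2] cycloaddition, four carbons from the diene and two from the alkyne, with C1–C2 and C5–C6 as the new bonds. The only stereocentre, the ketal carbon of 10, arises racemic and is erased on aromatisation, so no stereocontrol is needed. The selectivity required is regiochemical and is secured by the matched polarisation of the ketene acetal diene (largest HOMO coefficient at C4) and the ynoate (largest LUMO coefficient at the β-carbon), reinforced by the electron-poor aryl ester, while the neutral thermal conditions should spare the benzyl and aryl esters.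

**Step 6**
Reactants: 11 benzyl perlatolate
Product: 12 perlatolic acid
Conditions: H2 (1 atm), Pd/C (10 wt% Pd), EtOAc, rt
Reagents that add atoms: none
Why: Catalytic hydrogenolysis of the benzyl ester should free the carboxylic acid under neutral conditions that leave the depside aryl ester, the aryl methyl ether and both phenols untouched.

**Compound list**
1 | olivetol (5-pentylbenzene-1,3-diol) | CCCCCc1cc(O)cc(O)c1 | starting material
2 | olivetolic acid (2,4-dihydroxy-6-pentylbenzoic acid) | CCCCCc1cc(O)cc(O)c1C(=O)O | intermediate
3 | benzyl bromide | BrCc1ccccc1 | starting material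
4 | benzyl olivetolate (benzyl 2,4-dihydroxy-6-pentylbenzoate) | CCCCCc1cc(O)cc(O)c1C(=O)OCc1ccccc1 | intermediate
5 | oct-2-ynoic acid | CCCCCC#CC(=O)O | starting material
6 | benzyl 2-hydroxy-4-(oct-2-ynoyloxy)-6-pentylbenzoate | CCCCCC#CC(=O)Oc1cc(O)c(C(=O)OCc2ccccc2)c(CCCCC)c1 | intermediate
7 | methyl (E)-3-methoxybut-2-enoate | CO/C(C)=C/C(=O)OC | starting material
8 | 1,3-dimethoxy-1-(trimethylsilyloxy)buta-1,3-diene (Brassard diene, geometric mixture at C1=C2) | C=C(OC)C=C(OC)O[Si](C)(C)C | intermediate
9 | benzyl 4-(oct-2-ynoyloxy)-6-pentyl-2-(trimethylsilyloxy)benzoate (silyl ether of 6, not isolated) | CCCCCC#CC(=O)Oc1cc(O[Si](C)(C)C)c(C(=O)OCc2ccccc2)c(CCCCC)c1 | intermediate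
10 | benzyl 4-{[4,6-dimethoxy-2-pentyl-6-(trimethylsilyloxy)cyclohexa-1,4-diene-1-carbonyl]oxy}-6-pentyl-2-(trimethylsilyloxy)benzoate (racemic cycloadduct, not isolated) | CCCCCC1=C(C(=O)Oc2cc(O[Si](C)(C)C)c(C(=O)OCc3ccccc3)c(CCCCC)c2)C(OC)(O[Si](C)(C)C)C=C(OC)C1 | intermediate
11 | benzyl perlatolate (benzyl 2-hydroxy-4-[(2-hydroxy-4-methoxy-6-pentylbenzoyl)oxy]-6-pentylbenzoate) | CCCCCc1cc(OC(=O)c2c(O)cc(OC)cc2CCCCC)cc(O)c1C(=O)OCc1ccccc1 | intermediate
12 | perlatolic acid (2-hydroxy-4-[(2-hydroxy-4-methoxy-6-pentylbenzoyl)oxy]-6-pentylbenzoic acid) | CCCCCc1cc(OC(=O)c2c(O)cc(OC)cc2CCCCC)cc(O)c1C(=O)O | target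

**Step count**
Total: 6 steps. Longest linear sequence: 5 steps (steps 1, 2, 3, 5, 6); step 4 is a one-step side branch.

**Steps most likely to fail**

Step 5. The cycloaddition to the β-alkyl ynoate may be slower than the thermal decay of the diene. The nucleophilic ketene acetal may attack the activated aryl ester instead of the triple bond. The ketal of the adduct may partly aromatise by loss of silanol and so give the 2-methyl ether. The fallback runs the same benzannulation on a simple ester and joins the two rings afterwards by a classical depside esterification. It sets out from 5, 8 and 4. Fischer esterification of 5 (MeOH, catalytic H2SO4) should give methyl oct-2-ynoate F1. F1 and 8, heated neat at 120–130 °C and then treated with dilute HCl, should give methyl 2-hydroxy-4-methoxy-6-pentylbenzoate F2. Benzylation (BnBr, K2CO3, DMF) should give methyl 2-(benzyloxy)-4-methoxy-6-pentylbenzoate F3, and saponification (KOH, aqueous DMSO, 90 °C) should give 2-(benzyloxy)-4-methoxy-6-pentylbenzoic acid F4. F4 and 4 with trifluoroacetic anhydride in toluene at rt should give benzyl 2'-O-benzylperlatolate F5, acylation again falling on the free 4-OH. Hydrogenolysis (H2, Pd/C, EtOAc) removes both benzyl groups and comes back to the route at 12.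

Step 1. Carboxylation at C2, between the two hydroxyls, may compete with attack at C4, and the β-resorcylic acid may decarboxylate during acidic work-up. The fallback sets out from 1 and installs the carbon at the aldehyde oxidation level. Vilsmeier–Haack formylation (POCl3, DMF, 0 °C to rt, then aqueous hydrolysis), directed para to one hydroxyl, should give 2,4-dihydroxy-6-pentylbenzaldehyde F6. Lindgren–Pinnick oxidation (NaClO2, NaH2PO4, sulfamic acid as hypochlorite scavenger, aqueous dioxane, 0 °C) should then give the acid, and the route is rejoined at 2.

Step 3. DMAP or the phenoxide may add in conjugate fashion to the activated triple bond, the O-acylisourea may rearrange to the N-acylurea, or both phenols may be acylated. The fallback sets out from 5 and replaces carbodiimide activation by a preformed acyl chloride, with no nucleophilic catalyst present. Oxalyl chloride and catalytic DMF in CH2Cl2 should convert 5 into oct-2-ynoyl chloride F7. F7 is added at −40 °C to 4 and 2,6-lutidine in CH2Cl2, and the route is rejoined at 6.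

**Further compounds**
F1 | step 5 | methyl oct-2-ynoate | CCCCCC#CC(=O)OC
F2 | step 5 | methyl 2-hydroxy-4-methoxy-6-pentylbenzoate | CCCCCc1cc(OC)cc(O)c1C(=O)OC
F3 | step 5 | methyl 2-(benzyloxy)-4-methoxy-6-pentylbenzoate | CCCCCc1cc(OC)cc(OCc2ccccc2)c1C(=O)OC
F4 | step 5 | 2-(benzyloxy)-4-methoxy-6-pentylbenzoic acid | CCCCCc1cc(OC)cc(OCc2ccccc2)c1C(=O)O
F5 | step 5 | benzyl 2'-O-benzylperlatolate (benzyl 4-{[2-(benzyloxy)-4-methoxy-6-pentylbenzoyl]oxy}-2-hydroxy-6-pentylbenzoate) | CCCCCc1cc(OC(=O)c2c(OCc3ccccc3)cc(OC)cc2CCCCC)cc(O)c1C(=O)OCc1ccccc1
F6 | step 1 | 2,4-dihydroxy-6-pentylbenzaldehyde | CCCCCc1cc(O)cc(O)c1C=O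
F7 | step 3 | oct-2-ynoyl chloride | CCCCCC#CC(=O)Cl
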